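**Retrosynthetic overview**

1. The strategy rests on the cyclobutane C4–C5–C11–C10 inside the bicyclo[3.1.1]heptenone. C4 is the γ-carbon of the C1 enone and the C9–O bond is anti to C4–C10, so C4–C10 is cut to a 9,10-epoxide and a C1 silyl dienol ether on a cis-fused bicyclo[5.4.0]undecane.
2. Seven-membered ring: ring-closing metathesis at C9=C10 between an isopropenyl group on C11 and an allyl group on C7. C10 is carried as a carboxyl carbon and C1 as a silyl ether, so C11 is never flanked by two carbonyl groups.
3. Six-membered ring: Diels–Alder reaction of (E)-3-methyl-1-silyloxybutadiene with a 5,6-dihydropyran-2-one that holds O7 as a ring atom. Addition anti to the C7 allyl branch sets C5 and C11 (cis) relative to C7.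
4. Lactone: from neopentyl glycol (C5, C6, C7 and both C6 methyls), allyl acetate (C8, C9) and a ketenylidene ylide (C10, C11). C7 is set by asymmetric allylation.
5. Ring order: lactone, six-membered ring, seven-membered ring, four-membered ring. The esters come last (C7 tiglate, then C9 angelate).

Key step: step 15

Remark: longipinane numbering (C1 ketone, C2=C3 with methyl on C3, cyclobutane C4–C5–C11–C10, C6 gem-dimethyl, C7, C8, C9, C10 methyl) is used for all intermediates. "Lower face" means the face of the seven-membered ring that carries H5 and H11.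
Remark: the ligand antipode in step 1 is assumed to be the one that gives the 3R alcohol. C1 of compounds 10 to 16 is an epimer mixture that is removed in step 12.

**Route**

Step 1
Reactants: 1 2,2-dimethylpropane-1,3-diol; 2 allyl acetate
Product: 3 (3R)-2,2-dimethylhex-5-ene-1,3-diol
Conditions: [Ir(cod)Cl]2 (2.5 mol %), (R)-Cl,MeO-BIPHEP (5 mol %), 4-chloro-3-nitrobenzoic acid (10 mol %), Cs2CO3 (20 mol %), 1 (3 equiv), dioxane, 90 °C
Reagents that add atoms: none
Why: Krische allylation from the alcohol oxidation level, in which the iridium catalyst dehydrogenates one CH2OH group and the chiral π-allyliridium species allylates the aldehyde on one face, so the ligand sets C7, and the excess of diol should hold back the second allylation.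

Step 2
Reactants: 3 (3R)-2,2-dimethylhex-5-ene-1,3-diol
Product: 4 (3R)-3-hydroxy-2,2-dimethylhex-5-enal
Conditions: TEMPO (10 mol %), PhI(OAc)2, CH2Cl2, rt
Reagents that add atoms: none
Why: the oxoammonium oxidation is selective for the primary alcohol over the hindered secondary one, and the aldehyde has no α-hydrogen, so C7 is not at risk.

Step 3
Reactants: 4 (3R)-3-hydroxy-2,2-dimethylhex-5-enal; 5 (triphenylphosphoranylidene)ketene
Product: 7 (6R)-6-allyl-5,5-dimethyl-5,6-dihydro-2H-pyran-2-one, via ester ylide 6 (not isolated)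
Conditions: toluene, 110 °C
Reagents that add atoms: none
Why: Bestmann lactonisation, in which the alcohol adds to the ketenylidene ylide and the ester ylide closes by intramolecular Wittig reaction on the neopentyl aldehyde, which can only give the ring (cis) alkene C5=C11.

Step 4
Reactants: 8 3-methylbut-2-enal
Product: 9 (E)-3-methyl-1-(triethylsilyloxy)buta-1,3-diene
Conditions: Et3SiOTf, Et3N, Et2O, 0 °C → rt
Reagents that add atoms: triethylsilyl triflate, CC[Si](CC)(CC)OS(=O)(=O)C(F)(F)F
Why: soft enolisation of the enal (O-silylation, then loss of a γ-hydrogen) is the usual way to (E)-1-silyloxy-3-methylbutadienes.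

Step 5
Reactants: 7 (6R)-6-allyl-5,5-dimethyl-5,6-dihydro-2H-pyran-2-one; 9 (E)-3-methyl-1-(triethylsilyloxy)buta-1,3-diene
Product: 10 cis-fused lactone 3-allyl-4,4,6-trimethyl-8-(triethylsilyloxy)-3,4,4a,5,8,8a-hexahydroisochromen-1-one (H5 and H11 cis, allyl on C7 trans to C4 across the lactone ring, C1 epimers)
Conditions: 9 (3 equiv), CH2Cl2, 13 kbar, 40 °C
Reagents that add atoms: none
Why: Diels–Alder reaction under high pressure, in which the silyloxy terminus C1 bonds to the α-carbon C11 and the CH2 terminus C4 to the β-carbon C5 (ortho/para rule), suprafacial addition makes H5 and H11 cis, and the diene should come to the lactone face anti to the pseudo-equatorial C7 allyl group and the pseudo-axial C6 methyl, which places C4 and C1 on the same side as O7 in the later seven-membered ring.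

Step 6
Reactants: 10 cis-fused Diels–Alder lactone
Product: 11 N-methoxy-N-methyl amide with free C7 hydroxyl (cyclohexene with cis C5–C(CH3)2–CH(OH)–allyl and C11–C(=O)N(OMe)Me, C1–OSiEt3, C2=C3)
Conditions: MeNH(OMe)·HCl, AlMe3, CH2Cl2, 0 °C → rt
Reagents that add atoms: N,O-dimethylhydroxylamine hydrochloride, CNOC.Cl
Why: Weinreb aminolysis of the lactone with the aluminium amide is not basic, so the α-centre C11 and the β-silyloxy group should survive, and it frees O7 and prepares C10 for one methyl addition.

Step 7
Reactants: 11 hydroxy Weinreb amide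
Product: 12 C7 tert-butyldimethylsilyl ether of 11
Conditions: t-BuMe2SiOTf, 2,6-lutidine, CH2Cl2, −78 → 0 °C
Reagents that add atoms: tert-butyldimethylsilyl triflate, CC(C)(C)[Si](C)(C)OS(=O)(=O)C(F)(F)F
Why: the silyl triflate silylates the hindered neopentyl alcohol, and doing so at once should prevent relactonisation.

Step 8
Reactants: 12 silylated Weinreb amide
Product: 13 methyl ketone (C11–C(=O)CH3)
Conditions: MeLi, THF, −78 °C; aq. NH4Cl
Reagents that add atoms: methyllithium, [Li]C
Why: Weinreb ketone synthesis, in which the chelated tetrahedral adduct stops at the ketone and brings in the future C10 methyl.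

Step 9
Reactants: 13 methyl ketone
Product: 14 triene with isopropenyl on C11 and allyl on C7
Conditions: Cp2TiMe2, toluene, 70 °C
Reagents that add atoms: dimethyltitanocene, C[Ti](C)(C1C=CC=C1)C1C=CC=C1
Why: Petasis methylenation, whose non-basic titanium methylidene olefinates a hindered, epimerisable ketone without touching C11 or the β-silyloxy group.

Step 10
Reactants: 14 triene
Product: 15 cis-fused 7-(tert-butyldimethylsilyloxy)-1-(triethylsilyloxy)-3,6,6,10-tetramethylbicyclo[5.4.0]undeca-2,9-diene (longipinane numbering)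
Conditions: RuCl2(H2IMes)(PCy3)(=CHPh) (second-generation Grubbs catalyst, 5 mol %), toluene, 80 °C
Reagents that add atoms: none
Why: ring-closing metathesis of the allyl and isopropenyl groups, held cis on C5 and C11, closes the seven-membered ring as the trisubstituted C9=C10 alkene, while the trisubstituted C2=C3 ring alkene is inert.

Step 11
Reactants: 15 bicyclic bis-silyl ether
Product: 16 C1 allylic alcohol
Conditions: PPTS, MeOH/CH2Cl2, 0 °C
Reagents that add atoms: none
Why: acid-catalysed methanolysis cleaves the unhindered allylic triethylsilyl ether much faster than the neopentyl tert-butyldimethylsilyl ether.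

Step 12
Reactants: 16 C1 allylic alcohol
Product: 17 cis-fused 7-(tert-butyldimethylsilyloxy)-3,6,6,10-tetramethylbicyclo[5.4.0]undeca-2,9-dien-1-one
Conditions: Dess–Martin periodinane, NaHCO3, CH2Cl2, 0 °C
Reagents that add atoms: none
Why: Dess–Martin oxidation under buffered conditions gives the conjugated enone and should neither move the β,γ double bond nor epimerise C11.

Step 13
Reactants: 17 dienone
Product: 18 9,10-epoxy enone (epoxide oxygen on the lower face, trans to O7; C10 methyl on the upper face)
Conditions: mCPBA, NaHCO3, CH2Cl2, 0 °C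
Reagents that add atoms: 3-chloroperbenzoic acid, OOC(=O)c1cccc(Cl)c1
Why: Prilezhaev epoxidation, in which the enone alkene is too electron-poor to react and the peracid should attack C9=C10 from the face of H11, anti to the C11–C1 bond and to the C7 silyloxy group, which sets C9 and C10.

Step 14
Reactants: 18 9,10-epoxy enone
Product: 19 9,10-epoxy-7-(tert-butyldimethylsilyloxy)-1-(trimethylsilyloxy)bicyclo[5.4.0]undeca-1,3-diene (trimethylsilyl dienol ether, C1=C2 and C3=C4)
Conditions: Me3SiOTf (1.1 equiv), Et3N (3 equiv), CH2Cl2, −78 → −20 °C; used crude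
Reagents that add atoms: trimethylsilyl triflate, C[Si](C)(C)OS(=O)(=O)C(F)(F)F
Why: soft enolisation, in which the O-silylated enone loses a proton from the unhindered γ-CH2 (C4) and not from the hindered methine C11, gives the through-conjugated dienol ether as with steroidal enones, and the amine-buffered triflate at low temperature is meant to spare the epoxide.

Step 15
Reactants: 19 trimethylsilyl dienol ether
Product: 21 9-hydroxy-7-(tert-butyldimethylsilyloxy)longipin-2-en-1-one, via C9 trimethylsilyl ether 20 (not isolated)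
Conditions: Me3SiOTf (0.2 equiv), 2,6-di-tert-butyl-4-methylpyridine (0.3 equiv), CH2Cl2, −78 → −40 °C; then K2CO3, MeOH, 0 °C
Reagents that add atoms: none
Why: Proposed new method: the silyl triflate activates the epoxide oxygen and polarises the tertiary C10–O bond, the γ-carbon C4 of the dienol ether (held at about a 1,3-diaxial distance from C10 by the cis ring fusion, C10 axial and C6 equatorial on the cyclohexadiene) attacks C10 from the side opposite the oxygen, and the silyl group of the resulting oxocarbenium ion passes on to an epoxide oxygen, so the step is an isomerisation of 19 to the silyl ether 20 of the enone. The closest known reactions are Lewis-acid (Mukaiyama-type) openings of epoxides and acetals by silyl enol ethers, cation–olefin closures of epoxy alkenes, and anionic 4-exo epoxide openings of the epoxynitrile type; a vinylogous, cyclobutane-forming version at a tertiary centre is not known. The four-membered ring C4–C5–C11–C10 closes in the 4-exo-tet mode, and the same bond completes the bicyclo[3.1.1]heptenone. C10 is set by inversion (anti opening), which turns its methyl group towards the enone bridge and leaves O9 anti to C4–C10, and C4 can only become the bridgehead on the face of C10 because C5 and C11 are cis. The step needs attack by C4 and not by C2 (which would give a cyclobutanone and lose the enone conjugation) and bond formation at C10 and not at C9 (5-endo at a carbon with little cationic character); ring strain is paid for by epoxide opening and return of the conjugated enone. The competing process is a 1,2-shift of hydride or of a ring bond to the C10 cation, which low temperature, a non-nucleophilic counter-ion and the short C4–C10 distance are meant to outrun.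

Step 16
Reactants: 21 9-hydroxy-7-(tert-butyldimethylsilyloxy)longipin-2-en-1-one
Product: 22 9-(allyloxycarbonyloxy)-7-(tert-butyldimethylsilyloxy)longipin-2-en-1-one
Conditions: allyl chloroformate, pyridine, DMAP (cat.), CH2Cl2, 0 °C → rt
Reagents that add atoms: allyl chloroformate, C=CCOC(Cl)=O
Why: carbonate formation blocks O9 with a group that palladium removes under neutral conditions, orthogonal to the silyl ether, the later tiglate and the enone.

Step 17
Reactants: 22 allyl carbonate
Product: 23 9-(allyloxycarbonyloxy)-7-hydroxylongipin-2-en-1-one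
Conditions: HF·pyridine, pyridine/THF, 0 °C → rt
Reagents that add atoms: none
Why: fluoride cleaves the hindered C7 silyl ether, and the carbonate and the enone are stable to buffered HF.

Step 18
Reactants: 23 C7 alcohol
Product: 24 9-(allyloxycarbonyloxy)-7-tigloyloxylongipin-2-en-1-one
Conditions: (E)-2-methylbut-2-enoyl chloride, Et3N, DMAP, CH2Cl2, rt → 40 °C
Reagents that add atoms: tigloyl chloride, C/C=C(\C)C(Cl)=O
Why: DMAP-catalysed acylation with the geometrically stable E acid chloride gives the C7 tiglate.

Step 19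
Reactants: 24 tiglate allyl carbonate
Product: 25 9-hydroxy-7-tigloyloxylongipin-2-en-1-one
Conditions: Pd(PPh3)4 (5 mol %), morpholine, THF, rt
Reagents that add atoms: none
Why: Tsuji–Trost deallylation (π-allylpalladium formation, loss of CO2, capture of the allyl group by morpholine) frees O9 without base or acid.

Step 20
Reactants: 25 9-hydroxy-7-tigloyloxylongipin-2-en-1-one
Product: 26 (4R,5S,7R,9R,10R,11R)-9-angeloyloxy-7-tigloyloxylongipin-2-en-1-one (CNP0236543.2)
Conditions: angelic acid, 2,4,6-trichlorobenzoyl chloride, Et3N, toluene, rt; then 25, toluene, 80 °C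
Reagents that add atoms: angelic acid, C/C=C(/C)C(=O)O
Why: Yamaguchi-type acylation with the mixed anhydride and no nucleophilic catalyst should transfer the Z acyl group without isomerisation, and the angelate comes last because it is the geometrically labile ester.

**Compound list**

1 | 2,2-dimethylpropane-1,3-diol (neopentyl glycol) | OCC(C)(C)CO | starting material
2 | allyl acetate | C=CCOC(C)=O | starting material
3 | (3R)-2,2-dimethylhex-5-ene-1,3-diol | C=CC[C@@H](O)C(C)(C)CO | intermediate
4 | (3R)-3-hydroxy-2,2-dimethylhex-5-enal | C=CC[C@@H](O)C(C)(C)C=O | intermediate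
5 | (triphenylphosphoranylidene)ketene (Bestmann ylide) | O=C=C=P(c1ccccc1)(c1ccccc1)c1ccccc1 | starting material
6 | (3R)-2,2-dimethyl-1-oxohex-5-en-3-yl (triphenylphosphoranylidene)acetate (ester ylide, not isolated) | C=CC[C@@H](OC(=O)C=P(c1ccccc1)(c1ccccc1)c1ccccc1)C(C)(C)C=O | intermediate
7 | (6R)-6-allyl-5,5-dimethyl-5,6-dihydro-2H-pyran-2-one | C=CC[C@H]1OC(=O)C=CC1(C)C | intermediate
8 | 3-methylbut-2-enal | CC(C)=CC=O | starting material
9 | (E)-3-methyl-1-(triethylsilyloxy)buta-1,3-diene | CC[Si](CC)(CC)O/C=C/C(C)=C | intermediate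
10 | cis-fused lactone 3-allyl-4,4,6-trimethyl-8-(triethylsilyloxy)-3,4,4a,5,8,8a-hexahydroisochromen-1-one (C1 epimers) | C=CC[C@H]1OC(=O)[C@@H]2C(O[Si](CC)(CC)CC)C=C(C)C[C@@H]2C1(C)C | intermediate
11 | hydroxy Weinreb amide (C7–OH, C11–C(=O)N(OMe)Me, C1–OSiEt3; C1 epimers) | C=CC[C@@H](O)C(C)(C)[C@H]1CC(C)=CC(O[Si](CC)(CC)CC)[C@H]1C(=O)N(C)OC | intermediate
12 | C7 tert-butyldimethylsilyl ether of 11 | C=CC[C@@H](O[Si](C)(C)C(C)(C)C)C(C)(C)[C@H]1CC(C)=CC(O[Si](CC)(CC)CC)[C@H]1C(=O)N(C)OC | intermediate
13 | methyl ketone (C11–C(=O)CH3) | C=CC[C@@H](O[Si](C)(C)C(C)(C)C)C(C)(C)[C@H]1CC(C)=CC(O[Si](CC)(CC)CC)[C@H]1C(C)=O | intermediate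
14 | triene (C11 isopropenyl, C7 allyl) | C=CC[C@@H](O[Si](C)(C)C(C)(C)C)C(C)(C)[C@H]1CC(C)=CC(O[Si](CC)(CC)CC)[C@H]1C(C)=C | intermediate
15 | cis-fused 7-(tert-butyldimethylsilyloxy)-1-(triethylsilyloxy)-3,6,6,10-tetramethylbicyclo[5.4.0]undeca-2,9-diene | CC1=CC[C@@H](O[Si](C)(C)C(C)(C)C)C(C)(C)[C@H]2CC(C)=CC(O[Si](CC)(CC)CC)[C@@H]12 | intermediate
16 | C1 alcohol of 15 | CC1=CC[C@@H](O[Si](C)(C)C(C)(C)C)C(C)(C)[C@H]2CC(C)=CC(O)[C@@H]12 | intermediate
17 | cis-fused 7-(tert-butyldimethylsilyloxy)-3,6,6,10-tetramethylbicyclo[5.4.0]undeca-2,9-dien-1-one | CC1=CC[C@@H](O[Si](C)(C)C(C)(C)C)C(C)(C)[C@H]2CC(C)=CC(=O)[C@@H]12 | intermediate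
18 | 9,10-epoxy enone (oxygen on the lower face) | O1[C@@H]2C[C@@H](O[Si](C)(C)C(C)(C)C)C(C)(C)[C@H]3CC(C)=CC(=O)[C@H]3[C@]12C | intermediate
19 | 9,10-epoxy-7-(tert-butyldimethylsilyloxy)-1-(trimethylsilyloxy)bicyclo[5.4.0]undeca-1,3-diene (key-step precursor) | O1[C@@H]2C[C@@H](O[Si](C)(C)C(C)(C)C)C(C)(C)[C@H]3C=C(C)C=C(O[Si](C)(C)C)[C@H]3[C@]12C | intermediate
20 | 7-(tert-butyldimethylsilyloxy)-9-(trimethylsilyloxy)longipin-2-en-1-one (not isolated) | C[Si](C)(C)O[C@@H]1C[C@@H](O[Si](C)(C)C(C)(C)C)C(C)(C)[C@@H]2[C@H]3C(=O)C=C(C)[C@@H]2[C@]31C | intermediate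
21 | 9-hydroxy-7-(tert-butyldimethylsilyloxy)longipin-2-en-1-one (key-step product) | O[C@@H]1C[C@@H](O[Si](C)(C)C(C)(C)C)C(C)(C)[C@@H]2[C@H]3C(=O)C=C(C)[C@@H]2[C@]31C | intermediate
22 | 9-(allyloxycarbonyloxy)-7-(tert-butyldimethylsilyloxy)longipin-2-en-1-one | C=CCOC(=O)O[C@@H]1C[C@@H](O[Si](C)(C)C(C)(C)C)C(C)(C)[C@@H]2[C@H]3C(=O)C=C(C)[C@@H]2[C@]31C | intermediate
23 | 9-(allyloxycarbonyloxy)-7-hydroxylongipin-2-en-1-one | C=CCOC(=O)O[C@@H]1C[C@@H](O)C(C)(C)[C@@H]2[C@H]3C(=O)C=C(C)[C@@H]2[C@]31C | intermediate
24 | 9-(allyloxycarbonyloxy)-7-tigloyloxylongipin-2-en-1-one | C=CCOC(=O)O[C@@H]1C[C@@H](OC(=O)/C(C)=C/C)C(C)(C)[C@@H]2[C@H]3C(=O)C=C(C)[C@@H]2[C@]31C | intermediate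
25 | 9-hydroxy-7-tigloyloxylongipin-2-en-1-one | O[C@@H]1C[C@@H](OC(=O)/C(C)=C/C)C(C)(C)[C@@H]2[C@H]3C(=O)C=C(C)[C@@H]2[C@]31C | intermediate
26 | (4R,5S,7R,9R,10R,11R)-9-angeloyloxy-7-tigloyloxylongipin-2-en-1-one | C/C=C(/C)C(=O)O[C@@H]1C[C@@H](OC(=O)/C(C)=C/C)C(C)(C)[C@@H]2[C@H]3C(=O)C=C(C)[C@@H]2[C@]31C | target

Total step count: 20. Longest linear sequence: 19 steps (steps 1 to 3 and 5 to 20; step 4 is a one-step side branch).

**Steps most likely to fail**

Step 15. What may go wrong: the developing C10 cation is diverted by a 1,2-shift of hydride or of a ring bond, the silylated epoxide eliminates to an allylic silyl ether, or the dienol ether closes through C2. The fallback makes the same bond by the anionic counterpart, an epoxysulfone cyclisation of the epoxynitrile type, and sets out from 19. N-Bromosuccinimide (THF, −78 °C) should brominate the dienol ether at the γ-carbon to give the 4-bromo-9,10-epoxy enone F1 (either C4 epimer; they interconvert by bromide exchange). PhSO2Na in DMF should give the 4-(phenylsulfonyl)-9,10-epoxy enone F2. Cs2CO3 in MeCN deprotonates only the doubly activated C4–H, and the sulfonyl carbanion should open the epoxide at C10 in the 4-exo-tet mode to give 9-hydroxy-4-(phenylsulfonyl)-7-(tert-butyldimethylsilyloxy)longipin-2-en-1-one F3. Reductive removal of the bridgehead sulfone with Al(Hg) in wet THF comes back to the route at 21.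

Step 5. What may go wrong: no cycloaddition at the neopentyl β-carbon of the lactone while the silyloxy diene slowly hydrolyses or polymerises. The fallback replaces the diene by a far more nucleophilic vinylketene acetal and sets out from 7. Methyl 3-methylbut-2-enoate (COC(=O)C=C(C)C) with LiN(i-Pr)2 and Me3SiCl gives 1-methoxy-3-methyl-1-(trimethylsilyloxy)buta-1,3-diene F4. Its annulation with 7 (toluene, 110 °C; concerted or Michael–Claisen) should give the C1 mixed ketal cycloadduct F5 on the same lactone face. Dilute HCl in THF hydrolyses F5 to the cis-fused keto lactone F6. Luche reduction (NaBH4, CeCl3·7H2O, MeOH, −78 °C) gives the C1 hydroxy lactone F7, and Et3SiCl with imidazole comes back to the route at 10.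

Step 20. What may go wrong: acyl transfer to the hindered C9 hydroxyl is slow and the activated angelic acid isomerises to the E (tigloyl) form. The fallback builds the Z alkene on the ester and sets out from 25. Esterification with 2-[bis(2,2,2-trifluoroethoxy)phosphoryl]propanoic acid (dicyclohexylcarbodiimide, DMAP) gives the C9 phosphonopropionate F8. Still–Gennari olefination with acetaldehyde (KN(SiMe3)2, 18-crown-6, THF, −78 °C) should give the Z-2-methylbut-2-enoate and so comes back to the route at 26.

**Further compounds**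

F1 | step 15 | 4-bromo-9,10-epoxy-7-(tert-butyldimethylsilyloxy)-3,6,6,10-tetramethylbicyclo[5.4.0]undec-2-en-1-one | O1[C@@H]2C[C@@H](O[Si](C)(C)C(C)(C)C)C(C)(C)[C@H]3C(Br)C(C)=CC(=O)[C@H]3[C@]12C
F2 | step 15 | 9,10-epoxy-4-(phenylsulfonyl)-7-(tert-butyldimethylsilyloxy)-3,6,6,10-tetramethylbicyclo[5.4.0]undec-2-en-1-one | O1[C@@H]2C[C@@H](O[Si](C)(C)C(C)(C)C)C(C)(C)[C@H]3C(S(=O)(=O)c4ccccc4)C(C)=CC(=O)[C@H]3[C@]12C
F3 | step 15 | 9-hydroxy-4-(phenylsulfonyl)-7-(tert-butyldimethylsilyloxy)longipin-2-en-1-one | O[C@@H]1C[C@@H](O[Si](C)(C)C(C)(C)C)C(C)(C)[C@@H]2[C@H]3C(=O)C=C(C)[C@]2(S(=O)(=O)c4ccccc4)[C@]31C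
F4 | step 5 | 1-methoxy-3-methyl-1-(trimethylsilyloxy)buta-1,3-diene | COC(O[Si](C)(C)C)=CC(C)=C
F5 | step 5 | C1 methyl trimethylsilyl ketal cycloadduct of 7 | C=CC[C@H]1OC(=O)[C@@H]2C(OC)(O[Si](C)(C)C)C=C(C)C[C@@H]2C1(C)C
F6 | step 5 | cis-fused keto lactone 3-allyl-4,4,6-trimethyl-3,4,4a,5-tetrahydroisochromene-1,8(8aH)-dione | C=CC[C@H]1OC(=O)[C@@H]2C(=O)C=C(C)C[C@@H]2C1(C)C
F7 | step 5 | C1 hydroxy lactone (C1 epimers) | C=CC[C@H]1OC(=O)[C@@H]2C(O)C=C(C)C[C@@H]2C1(C)C
F8 | step 20 | 9-{2-[bis(2,2,2-trifluoroethoxy)phosphoryl]propanoyloxy}-7-tigloyloxylongipin-2-en-1-one | CC(P(=O)(OCC(F)(F)F)OCC(F)(F)F)C(=O)O[C@@H]1C[C@@H](OC(=O)/C(C)=C/C)C(C)(C)[C@@H]2[C@H]3C(=O)C=C(C)[C@@H]2[C@]31C
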